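**Plan**
- The target is a meso (2R,3R,4S,5S)-tetrahydrofuran. The aroyl groups at C3/C4 are cis, the 4-hydroxyphenyl groups (rings B) at C2/C5 are cis, and each aryl group is trans to the neighbouring aroyl group.
- Enabling feature: each ring A carries the ketone on C1' and oxygen on C2' and C4'. C1'/C6' therefore map onto an alkynyl ketone and C2'–C5' onto a 1,1,3-trioxygenated butadiene, and the first cuts are C1'–C2' and C5'–C6' in both rings A.
- The resulting 3,4-bis(propynoyl)tetrahydrofuran is cut at both CO–C(sp) bonds (N-methoxy-N-methylamide plus ethynyl Grignard reagent). It is then cut at both C2/C5–aryl bonds (decarboxylative arylation of a 2,5-diacid).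
- The 2,5-diacid comes from C=C cleavage of the furan–maleic anhydride cycloadduct.
- Forward order: oxanorbornene, release of the tetrahydrofuran ring, attachment of rings B, installation of the ynones, closure of both rings A, then global deprotection.
- Stereochemistry: C3/C4 cis comes from suprafacial addition to the Z-dienophile. C2/C5 are set by radical capture anti to the adjacent ester. No absolute control is needed.

Key step: step 11

Remark: the four descriptors of the target describe a meso compound with a mirror plane through O1 and the midpoint of C3–C4. Only relative configuration has to be controlled, and desymmetrised intermediates are racemic. Ring atoms are O1, C2–C5; ring A = C1'–C6'.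

**Step 1**
Reactants: 1 furan; 2 maleic anhydride
Product: 3 exo-7-oxabicyclo[2.2.1]hept-5-ene-2,3-dicarboxylic anhydride (meso; anhydride ring on the side of the oxygen bridge)
Conditions: Et2O, rt, 48 h
Reagents that add atoms: none
Why: This is a reversible Diels–Alder reaction from which the thermodynamically preferred exo adduct crystallises, and suprafacial addition to the Z-dienophile fixes the cis relationship of the two carbonyl-bearing carbons, the future C3 and C4.

**Step 2**
Reactants: 3 exo anhydride
Product: 5 dimethyl exo,exo-7-oxabicyclo[2.2.1]hept-5-ene-2,3-dicarboxylate (meso), via half ester 4 (not isolated)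
Conditions: MeOH, cat. H2SO4, rt → 60 °C
Reagents that add atoms: methanol, CO
Why: Anhydride methanolysis followed by Fischer esterification is the standard access to this diester, touches no stereocentre, and opens the anhydride at rt before warming, so the retro-Diels–Alder reaction should stay slow.

**Step 3**
Reactants: 5 oxanorbornene diester
Product: 6 (2R,3R,4S,5S)-3,4-bis(methoxycarbonyl)tetrahydrofuran-2,5-dicarboxylic acid (meso; 2,3-trans, 3,4-cis, 4,5-trans)
Conditions: RuCl3·xH2O (cat.), NaIO4, EtOAc/MeCN/H2O, 0 °C → rt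
Reagents that add atoms: sodium periodate, [Na+].[O-]I(=O)(=O)=O; water, O
Why: Catalytic RuO4 oxidative cleavage turns the strained cis-alkene into two carboxylic acids without touching the ring carbons, and the ether alpha C–H bonds are deactivated by the flanking carbonyl groups.

**Step 4**
Reactants: 6 diacid
Product: 7 2,5-bis(1,3-dioxoisoindolin-2-yl) 3,4-dimethyl (2R,3R,4S,5S)-tetrahydrofuran-2,3,4,5-tetracarboxylate
Conditions: N-hydroxyphthalimide, DIC, cat. DMAP, CH2Cl2, 0 °C → rt
Reagents that add atoms: N-hydroxyphthalimide, O=C1c2ccccc2C(=O)N1O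
Why: This is a carbodiimide (Steglich-type) esterification to the redox-active N-acyloxyphthalimide, in which any bridged anhydride formed from the cis-2,5-diacid is reopened by N-hydroxyphthalimide and reactivated, so both acids should end as active esters.

**Step 5**
Reactants: 7 bis(N-acyloxyphthalimide); 8 1-(benzyloxy)-4-bromobenzene
Product: 11 dimethyl (2R,3R,4S,5S)-2,5-bis[4-(benzyloxy)phenyl]tetrahydrofuran-3,4-dicarboxylate (meso), via Grignard reagent 9 (not isolated), via arylzinc chloride 10 (not isolated)
Conditions: 8, Mg, LiCl, THF, rt; ZnCl2, 0 °C → rt; then 7, NiCl2(dme) (cat.), 4,4'-di-tert-butyl-2,2'-bipyridine (cat.), THF/DMF, rt; 1 M HCl work-up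
Reagents that add atoms: none
Why: In this nickel-catalysed decarboxylative Negishi-type arylation of redox-active esters, a reaction type shown for cyclic alpha-alkoxy acids, single-electron reduction expels CO2 and phthalimide anion, and each planarised alpha-oxy radical at C2/C5 is captured by arylnickel and coupled on the face anti to the adjacent C3/C4 ester, which sets 2,3-trans and 4,5-trans (hence 2,5-cis) whatever the configuration of 7 at these carbons.

**Step 6**
Reactants: 11 diaryl diester
Product: 12 (2R,3R,4S,5S)-2,5-bis[4-(benzyloxy)phenyl]-N3,N4-dimethoxy-N3,N4-dimethyltetrahydrofuran-3,4-dicarboxamide (meso)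
Conditions: MeNH(OMe)·HCl, iPrMgCl, THF, −20 → 0 °C; cold 1 M HCl
Reagents that add atoms: N,O-dimethylhydroxylamine hydrochloride, CNOC.Cl
Why: Ester aminolysis with the chloromagnesium amide of N,O-dimethylhydroxylamine is routinely applied to alpha-stereogenic esters, because the reagent is strongly nucleophilic and weakly basic at low temperature; C3/C4 epimerisation and beta-alkoxide elimination should therefore not compete, and epimerisation would only exchange the acyl/acyl cis contact for an aryl/acyl one.

**Step 7**
Reactants: 12 bis(N-methoxy-N-methylamide); 13 ethynylmagnesium bromide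
Product: 15 1,1'-{(2R,3R,4S,5S)-2,5-bis[4-(benzyloxy)phenyl]tetrahydrofuran-3,4-diyl}bis(prop-2-yn-1-one) (meso), via bis(magnesium hemiaminal) chelate 14 (not isolated)
Conditions: 13 (excess), THF, −20 → 0 °C; inverse quench into cold 1 M HCl
Reagents that add atoms: none
Why: In this Weinreb ketone synthesis the five-membered magnesium chelate stops each addition at the ketone level, and pouring the mixture into cold acid protonates the released N,O-dimethylhydroxylamine before it can add to the terminal ynones.

**Step 8**
Reactants: 16 acetyl chloride; 17 1,1-dichloroethene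
Product: 19 4,4-dichlorobut-3-en-2-one, via 4,4,4-trichlorobutan-2-one 18 (not isolated)
Conditions: AlCl3, CH2Cl2, 0 °C → rt; ice-water; steam distillation
Reagents that add atoms: none
Why: This is a Friedel–Crafts-type acylation of an alkene, in which the acylium ion adds to the CH2 terminus, chloride adds to the dichlorocarbenium centre, and HCl is then lost into conjugation.

**Step 9**
Reactants: 19 4,4-dichlorobut-3-en-2-one
Product: 20 4,4-dimethoxybut-3-en-2-one
Conditions: NaOMe (2 equiv), MeOH, 0 °C → rt
Reagents that add atoms: sodium methoxide, [Na+].[O-]C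
Why: Methoxide replaces both vinylic chlorides by twofold conjugate addition–elimination at the beta carbon of the enone.

**Step 10**
Reactants: 20 4,4-dimethoxybut-3-en-2-one
Product: 21 1,1-dimethoxy-3-(trimethylsilyloxy)buta-1,3-diene
Conditions: Me3SiCl, Et3N, cat. ZnCl2, toluene, 40 °C; filtration, distillation
Reagents that add atoms: chlorotrimethylsilane, C[Si](C)(C)Cl
Why: Soft enolisation and O-silylation of a methyl ketone can give only one silyloxydiene here, because the methyl group alone carries enolisable hydrogens.

**Step 11**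
Reactants: 15 bis-ynone; 21 1,1-dimethoxy-3-(trimethylsilyloxy)buta-1,3-diene (two equivalents react, excess used)
Product: 24 {(2R,3R,4S,5S)-2,5-bis[4-(benzyloxy)phenyl]tetrahydrofuran-3,4-diyl}bis[(4-hydroxy-2-methoxyphenyl)methanone] (meso), via bis(cyclohexadiene) cycloadduct 22 (not isolated), via bis(aryl silyl ether) 23 (not isolated)
Conditions: 21 (5 equiv), toluene, rt → 60 °C; then 0.1 M HCl/THF, rt
Reagents that add atoms: none
Why: Diene 21 is both a ketene acetal and a silyl enol ether, so in a concerted but strongly asynchronous normal-demand [4+2] cycloaddition its free CH2 terminus bonds to the terminal (beta) alkyne carbon and its C(OMe)2 terminus to the alpha carbon, giving the bis(cyclohexa-1,4-diene) 22. Each new ring then loses methanol from the ketal carbon and the ring CH2 to aromatise to 23, and dilute acid removes the silyl groups to give 24. The closest known reaction type is the Diels–Alder/aromatisation of 1,1-dialkoxy-3-silyloxybutadienes with propiolates and alkynyl ketones, which gives 4-hydroxy-2-methoxyaryl carbonyl compounds. Each ring A closes as a six-membered carbocycle by intermolecular cycloaddition that forms C1'–C2' and C5'–C6' in one event, and the two closures are independent and equivalent because of the mirror symmetry of 15. No stereocentre is created, and C2–C5 should stay intact because the medium is neutral and free of base and organometallic reagents, which also suppresses retro-oxa-Michael opening of the tetrahydrofuran. The step needs regioselectivity (oxygen ortho and para to the ketone), secured by the matched polarisation of ynone and diene, and chemoselectivity for the alkyne over the C=O group, secured by the unhindered terminal alkyne carbon as the most accessible electrophilic site.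

**Step 12**
Reactants: 24 bis(4-hydroxy-2-methoxyphenyl) diketone
Product: 25 [(2R,3R,4S,5S)-2,5-bis(4-hydroxyphenyl)tetrahydrofuran-3,4-diyl]bis[(2,4-dihydroxyphenyl)methanone] (meso; CNP0237262.1)
Conditions: BCl3 (excess), C6HMe5, CH2Cl2, −78 → 0 °C; ice-water
Reagents that add atoms: none
Why: In this Lewis-acid ether cleavage BCl3 with pentamethylbenzene as a non-basic benzyl-cation scavenger removes the aryl benzyl ethers at low temperature, and on warming boron chelated between the ketone oxygen and the ortho-methoxy group cleaves those methyl ethers selectively, while the absence of base leaves C3/C4 untouched.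

**Compound list**
1 | furan | c1ccoc1 | starting material
2 | maleic anhydride | O=C1OC(=O)C=C1 | starting material
3 | exo-7-oxabicyclo[2.2.1]hept-5-ene-2,3-dicarboxylic anhydride (meso) | O=C1OC(=O)[C@@H]2[C@H]1[C@H]1C=C[C@@H]2O1 | intermediate
4 | exo,exo-3-(methoxycarbonyl)-7-oxabicyclo[2.2.1]hept-5-ene-2-carboxylic acid (racemic, one enantiomer drawn) | COC(=O)[C@@H]1[C@H](C(=O)O)[C@H]2C=C[C@@H]1O2 | intermediate (not isolated)
5 | dimethyl exo,exo-7-oxabicyclo[2.2.1]hept-5-ene-2,3-dicarboxylate (meso) | COC(=O)[C@@H]1[C@H](C(=O)OC)[C@H]2C=C[C@@H]1O2 | intermediate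
6 | (2R,3R,4S,5S)-3,4-bis(methoxycarbonyl)tetrahydrofuran-2,5-dicarboxylic acid | COC(=O)[C@@H]1[C@H](C(=O)OC)[C@@H](C(=O)O)O[C@H]1C(=O)O | intermediate
7 | 2,5-bis(1,3-dioxoisoindolin-2-yl) 3,4-dimethyl (2R,3R,4S,5S)-tetrahydrofuran-2,3,4,5-tetracarboxylate | COC(=O)[C@@H]1[C@H](C(=O)OC)[C@@H](C(=O)ON2C(=O)c3ccccc3C2=O)O[C@H]1C(=O)ON1C(=O)c2ccccc2C1=O | intermediate
8 | 1-(benzyloxy)-4-bromobenzene | Brc1ccc(OCc2ccccc2)cc1 | starting material
9 | 4-(benzyloxy)phenylmagnesium bromide | Br[Mg]c1ccc(OCc2ccccc2)cc1 | intermediate (not isolated)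
10 | 4-(benzyloxy)phenylzinc chloride | Cl[Zn]c1ccc(OCc2ccccc2)cc1 | intermediate (not isolated)
11 | dimethyl (2R,3R,4S,5S)-2,5-bis[4-(benzyloxy)phenyl]tetrahydrofuran-3,4-dicarboxylate | COC(=O)[C@@H]1[C@H](C(=O)OC)[C@@H](c2ccc(OCc3ccccc3)cc2)O[C@H]1c1ccc(OCc2ccccc2)cc1 | intermediate
12 | (2R,3R,4S,5S)-2,5-bis[4-(benzyloxy)phenyl]-N3,N4-dimethoxy-N3,N4-dimethyltetrahydrofuran-3,4-dicarboxamide | CON(C)C(=O)[C@@H]1[C@H](C(=O)N(C)OC)[C@@H](c2ccc(OCc3ccccc3)cc2)O[C@H]1c1ccc(OCc2ccccc2)cc1 | intermediate
13 | ethynylmagnesium bromide | C#C[Mg]Br | starting material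
14 | bis(bromomagnesium hemiaminal) from twofold addition of 13 to 12 (hemiaminal carbons undefined) | C#CC(O[Mg]Br)(N(C)OC)[C@@H]1[C@H](C(O[Mg]Br)(C#C)N(C)OC)[C@@H](c2ccc(OCc3ccccc3)cc2)O[C@H]1c1ccc(OCc2ccccc2)cc1 | intermediate (not isolated)
15 | 1,1'-{(2R,3R,4S,5S)-2,5-bis[4-(benzyloxy)phenyl]tetrahydrofuran-3,4-diyl}bis(prop-2-yn-1-one) | C#CC(=O)[C@@H]1[C@H](C(=O)C#C)[C@@H](c2ccc(OCc3ccccc3)cc2)O[C@H]1c1ccc(OCc2ccccc2)cc1 | intermediate
16 | acetyl chloride | CC(=O)Cl | starting material
17 | 1,1-dichloroethene | C=C(Cl)Cl | starting material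
18 | 4,4,4-trichlorobutan-2-one | CC(=O)CC(Cl)(Cl)Cl | intermediate (not isolated)
19 | 4,4-dichlorobut-3-en-2-one | CC(=O)C=C(Cl)Cl | intermediate
20 | 4,4-dimethoxybut-3-en-2-one | CC(=O)C=C(OC)OC | intermediate
21 | 1,1-dimethoxy-3-(trimethylsilyloxy)buta-1,3-diene | COC(OC)=CC(=C)O[Si](C)(C)C | intermediate
22 | {(2R,3R,4S,5S)-2,5-bis[4-(benzyloxy)phenyl]tetrahydrofuran-3,4-diyl}bis{[6,6-dimethoxy-4-(trimethylsilyloxy)cyclohexa-1,4-dien-1-yl]methanone} | O=C(C1=CCC(O[Si](C)(C)C)=CC1(OC)OC)[C@@H]1[C@H](C(=O)C2=CCC(O[Si](C)(C)C)=CC2(OC)OC)[C@@H](c2ccc(OCc3ccccc3)cc2)O[C@H]1c1ccc(OCc2ccccc2)cc1 | intermediate (not isolated)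
23 | {(2R,3R,4S,5S)-2,5-bis[4-(benzyloxy)phenyl]tetrahydrofuran-3,4-diyl}bis{[2-methoxy-4-(trimethylsilyloxy)phenyl]methanone} | O=C(c1ccc(O[Si](C)(C)C)cc1OC)[C@@H]1[C@H](C(=O)c2ccc(O[Si](C)(C)C)cc2OC)[C@@H](c2ccc(OCc3ccccc3)cc2)O[C@H]1c1ccc(OCc2ccccc2)cc1 | intermediate (not isolated)
24 | {(2R,3R,4S,5S)-2,5-bis[4-(benzyloxy)phenyl]tetrahydrofuran-3,4-diyl}bis[(4-hydroxy-2-methoxyphenyl)methanone] | O=C(c1ccc(O)cc1OC)[C@@H]1[C@H](C(=O)c2ccc(O)cc2OC)[C@@H](c2ccc(OCc3ccccc3)cc2)O[C@H]1c1ccc(OCc2ccccc2)cc1 | intermediate
25 | [(2R,3R,4S,5S)-2,5-bis(4-hydroxyphenyl)tetrahydrofuran-3,4-diyl]bis[(2,4-dihydroxyphenyl)methanone] | O=C(c1ccc(O)cc1O)[C@@H]1[C@H](C(=O)c2ccc(O)cc2O)[C@@H](c2ccc(O)cc2)O[C@H]1c1ccc(O)cc1 | target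

**Step count**
Total step count: 12.
Longest linear sequence: 9 (steps 1–7, 11 and 12). Steps 8–10 form the diene branch.

**Steps most likely to fail**

1. Step 5, the twofold decarboxylative arylation.
   - What may go wrong: hydrolysis or premature reduction of the alpha-alkoxy active esters, beta-hydride elimination from the alkylnickel intermediate, stalling after the first coupling, or weak facial selectivity in the capture of the C2/C5 radicals.
   - Fallback: the radical coupling is replaced by polar substitution at the acetal oxidation level, setting out from diacid 6. Oxidative decarboxylation with Pb(OAc)4 and pyridine in THF should give dimethyl 3,4-cis-2,5-diacetoxytetrahydrofuran-3,4-dicarboxylate F1; its anomeric composition is of no consequence. Me3SiBr in CH2Cl2 should convert this into dimethyl 3,4-cis-2,5-dibromotetrahydrofuran-3,4-dicarboxylate F2, which is used crude. Substitution with arylzinc chloride 10 (made as in step 5, solvent changed to toluene) follows the reaction type used for aryl C-glycosides from glycosyl bromides. It should run through oxocarbenium ions attacked anti to the neighbouring ester, and it comes back to the route at diester 11.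

2. Step 11, the twofold cycloaddition and aromatisation.
   - What may go wrong: polymerisation of the terminal ynones on warming, conjugate addition of the liberated methanol, arrest at an open-chain Michael stage without ring closure, or incomplete reaction at the second ynone.
   - Fallback: ring A is brought in preformed, setting out from bis(N-methoxy-N-methylamide) 12. Bromine–lithium exchange of purchased 1-bromo-2,4-bis(benzyloxy)benzene with n-BuLi in THF at −78 °C should give 2,4-bis(benzyloxy)phenyllithium F3. Its addition to 12 at −78 °C with an acidic quench should give {(2R,3R,4S,5S)-2,5-bis[4-(benzyloxy)phenyl]tetrahydrofuran-3,4-diyl}bis{[2,4-bis(benzyloxy)phenyl]methanone} F4. Hydrogenolysis of all six benzyl ethers (H2, Pd/C, EtOAc/THF, rt) comes back to the route at target 25.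

3. Step 12, the global ether cleavage.
   - What may go wrong: Lewis-acid ionisation of the doubly benzylic C2–O and C5–O bonds, leading to ring opening, epimerisation or capture by the scavenger. Acid-induced Paal–Knorr-type cyclodehydration of the 1,4-diketone and incomplete demethylation are further risks.
   - Fallback: no methyl ether is ever formed, and the same ring A bonds are made, setting out from bis-ynone 15. Dimedone with Me3SiOTf and Et3N should give 5,5-dimethyl-1,3-bis(trimethylsilyloxy)cyclohexa-1,3-diene F5. Heating 15 with this diene in toluene (sealed vessel, 120–140 °C) should bring about cycloaddition and then cycloreversion with loss of 2-methylpropene. Desilylation on mildly acidic work-up should give {(2R,3R,4S,5S)-2,5-bis[4-(benzyloxy)phenyl]tetrahydrofuran-3,4-diyl}bis[(2,4-dihydroxyphenyl)methanone] F6. Neutral hydrogenolysis (H2, Pd/C, EtOAc, rt) comes back to the route at target 25 without any Lewis acid.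

**Further compounds**
F1 | step 5 | dimethyl 3,4-cis-2,5-diacetoxytetrahydrofuran-3,4-dicarboxylate (C2/C5 undefined) | COC(=O)[C@@H]1[C@H](C(=O)OC)C(OC(C)=O)OC1OC(C)=O
F2 | step 5 | dimethyl 3,4-cis-2,5-dibromotetrahydrofuran-3,4-dicarboxylate (C2/C5 undefined) | COC(=O)[C@@H]1[C@H](C(=O)OC)C(Br)OC1Br
F3 | step 11 | 2,4-bis(benzyloxy)phenyllithium | [Li]c1ccc(OCc2ccccc2)cc1OCc1ccccc1
F4 | step 11 | {(2R,3R,4S,5S)-2,5-bis[4-(benzyloxy)phenyl]tetrahydrofuran-3,4-diyl}bis{[2,4-bis(benzyloxy)phenyl]methanone} | O=C(c1ccc(OCc2ccccc2)cc1OCc1ccccc1)[C@@H]1[C@H](C(=O)c2ccc(OCc3ccccc3)cc2OCc2ccccc2)[C@@H](c2ccc(OCc3ccccc3)cc2)O[C@H]1c1ccc(OCc2ccccc2)cc1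
F5 | step 12 | 5,5-dimethyl-1,3-bis(trimethylsilyloxy)cyclohexa-1,3-diene | CC1(C)CC(O[Si](C)(C)C)=CC(O[Si](C)(C)C)=C1
F6 | step 12 | {(2R,3R,4S,5S)-2,5-bis[4-(benzyloxy)phenyl]tetrahydrofuran-3,4-diyl}bis[(2,4-dihydroxyphenyl)methanone] | O=C(c1ccc(O)cc1O)[C@@H]1[C@H](C(=O)c2ccc(O)cc2O)[C@@H](c2ccc(OCc3ccccc3)cc2)O[C@H]1c1ccc(OCc2ccccc2)cc1
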